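**Plan**

- Quinone numbering used below: C1 is the carbonyl carbon next to C2–OH, C3 carries the icosyl chain, C4 is the second carbonyl carbon, C5 carries OMe, C6 is the ring CH.
- Retrosynthesis: the O–tert-butyl bond at C2 and the quinone oxidation level are adjusted last. The ring bond C1–C6 is then cut (reverse 6π electrocyclization) and the C1–C4 bond re-formed, which folds the six-membered ring into a 4-(1-methoxyvinyl)cyclobutenone. Finally the C3–icosyl bond and the C4–C5 bond are cut, leaving a squaric ester.
- Enabling feature: C1(=O)–C2(OH)–C3(alkyl)–C4(=O) is a contiguous four-carbon unit with three oxygens, which is the squaric acid core, and C5(OMe)=C6H is a two-carbon enol ether. Strain in the four-membered ring and aromatization of the six-membered ring drive the ring expansion.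
- Forward: squarate plus 1-methoxyvinyllithium (C4–C5) with O-silylation; icosyllithium addition with 1,3-carbonyl transposition (C3–chain, fixes the substitution pattern); thermal ring opening and 6π closure builds the six-membered ring (C1–C6); desilylation and oxidation give the quinone; acid removes the tert-butyl group.
- Stereochemistry: the target has no stereocenter. The single sp3 ring carbon of 5 and 11 is racemic and disappears on aromatization. The dienylketene geometry comes from outward rotation of the silyloxy group.

Key step: step 4

Assumption: 1, 2 and 6 are taken as purchasable; all cyclobutenone intermediates are racemic (diastereomer mixtures where two sp3 ring carbons are present), which is without consequence for an achiral target.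

**Step 1**
Reactants: 1 di-tert-butyl squarate; 2 methyl vinyl ether
Product: 5 2,3-di-tert-butoxy-4-[(tert-butyldimethylsilyl)oxy]-4-(1-methoxyethenyl)cyclobut-2-en-1-one (racemic), via 1-methoxyvinyllithium 3 (not isolated), via lithium cyclobutenolate 4 (not isolated)
Conditions: 2 (excess), t-BuLi, THF, −78 → 0 °C; recool, add 1, THF, −78 °C; then TBSOTf, −78 → −20 °C; aq. NaHCO3
Reagents that add atoms: tert-butyldimethylsilyl trifluoromethanesulfonate (TBSOTf), CC(C)(C)[Si](C)(C)OS(=O)(=O)C(F)(F)F
Why: α-Lithiated methyl vinyl ether should add 1,2 to one of the two equivalent carbonyl groups of the squarate (organolithium 1,2-addition to a squaric ester) and the tertiary lithium alkoxide is silylated in the same flask (O-silylation with a silyl triflate), the new stereocenter forming as a racemate that is erased in step 4.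

**Step 2**
Reactants: 6 1-bromoicosane
Product: 7 1-iodoicosane
Conditions: NaI, acetone, reflux
Reagents that add atoms: sodium iodide (NaI), [Na+].[I-]
Why: Finkelstein reaction, an SN2 halide exchange driven by precipitation of NaBr, should give the primary iodide needed for a clean iodine–lithium exchange.

**Step 3**
Reactants: 5 2,3-di-tert-butoxy-4-[(tert-butyldimethylsilyl)oxy]-4-(1-methoxyethenyl)cyclobut-2-en-1-one; 7 1-iodoicosane
Product: 11 2-tert-butoxy-4-[(tert-butyldimethylsilyl)oxy]-3-icosyl-4-(1-methoxyethenyl)cyclobut-2-en-1-one (racemic), via icosyllithium 8 (not isolated), via lithium alkoxide 9 (not isolated), via tertiary trifluoroacetate 10 (not isolated)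
Conditions: 7, t-BuLi (2.1 equiv), Et2O/pentane, −78 °C → rt; add to 5, THF, −78 °C; then (CF3CO)2O, −78 → −20 °C; aq. NaHCO3
Reagents that add atoms: none
Why: Iodine–lithium exchange (the second equivalent of t-BuLi destroys the tert-butyl iodide formed) gives the primary alkyllithium, which should add 1,2 to the only carbonyl group of 5; trifluoroacetylation of the alkoxide and ionization then give an allyl cation held as an oxocarbenium ion by the distal tert-butoxy group, which sheds its tert-butyl group to unveil the transposed ketone (Stork–Danheiser-type alkylative 1,3-carbonyl transposition of a vinylogous ester), the transient second stereocenter being destroyed on ionization.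

**Step 4**
Reactants: 11 2-tert-butoxy-4-[(tert-butyldimethylsilyl)oxy]-3-icosyl-4-(1-methoxyethenyl)cyclobut-2-en-1-one
Product: 14 2-tert-butoxy-4-[(tert-butyldimethylsilyl)oxy]-3-icosyl-5-methoxyphenol, via dienylketene 12 (not isolated), via cyclohexa-2,4-dienone 13 (not isolated)
Conditions: PhMe (0.01 M, degassed), 110 °C, Ar
Reagents that add atoms: none
Why: Heating should trigger a conrotatory 4π electrocyclic opening of the strained cyclobutenone in which the silyloxy donor on the sp3 carbon rotates outward, so that the 1-methoxyvinyl group ends up cis to the ketene arm in dienylketene 12. The ketene carbon (the one next to the C–O-tert-butyl carbon) and the CH2 terminus of the enol ether then sit at the two ends of a hexatriene-type array, and a thermal disrotatory 6π electrocyclization joins them, closing the six-membered carbocycle as cyclohexa-2,4-dienone 13. Enolization of the CH2 group of 13 gives phenol 14, so release of ring strain and the gain of aromaticity make the cascade irreversible. The closest known reaction type is the thermal ring expansion of squarate-derived 4-alkenyl-4-oxycyclobutenones to hydroquinone derivatives (Moore-type ring expansion). No new stereocenter is formed, and the racemic sp3 carbon of 11 becomes an aromatic carbon. The step needs torquoselectivity, secured by the strong preference of an oxygen donor for outward rotation, and a single substitution pattern, secured because the order tert-butoxy, icosyl, silyloxy-carbinol around the four-membered ring was fixed in step 3; high dilution and an acid-free, degassed medium protect the ketene and the enol ether from bimolecular and hydrolytic side reactions.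

**Step 5**
Reactants: 14 2-tert-butoxy-4-[(tert-butyldimethylsilyl)oxy]-3-icosyl-5-methoxyphenol
Product: 16 2-tert-butoxy-3-icosyl-5-methoxy-1,4-benzoquinone, via hydroquinone 15 (not isolated)
Conditions: TBAF, AcOH, THF, 0 °C → rt; then Ag2O, MgSO4, Et2O, rt
Reagents that add atoms: none
Why: Buffered fluoride should cleave the aryl silyl ether (desilylation) and Ag2O then performs the mild two-electron oxidation of the 1,4-hydroquinone to the para-quinone without touching the tert-butyl and methyl ethers.

**Step 6**
Reactants: 16 2-tert-butoxy-3-icosyl-5-methoxy-1,4-benzoquinone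
Product: 17 Irisoquin-D (2-hydroxy-3-icosyl-5-methoxy-1,4-benzoquinone)
Conditions: TFA/CH2Cl2 (1:4), 0 °C → rt
Reagents that add atoms: none
Why: Acidolysis of the tert-butyl ether (E1 loss of 2-methylpropene from the protonated vinylogous tert-butyl ester) should free the hydroxyl group, while the methyl vinylogous ester cannot ionize and survives anhydrous acid.

**Compound list**

1 | di-tert-butyl squarate (3,4-di-tert-butoxycyclobut-3-ene-1,2-dione) | CC(C)(C)OC1=C(OC(C)(C)C)C(=O)C1=O | starting material
2 | methyl vinyl ether (methoxyethene) | COC=C | starting material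
3 | 1-methoxyvinyllithium | [Li]C(=C)OC | intermediate
4 | lithium 2,3-di-tert-butoxy-1-(1-methoxyethenyl)-4-oxocyclobut-2-en-1-olate (racemic) | [Li]OC1(C(=C)OC)C(=O)C(OC(C)(C)C)=C1OC(C)(C)C | intermediate
5 | 2,3-di-tert-butoxy-4-[(tert-butyldimethylsilyl)oxy]-4-(1-methoxyethenyl)cyclobut-2-en-1-one (racemic) | CC(C)(C)[Si](C)(C)OC1(C(=C)OC)C(=O)C(OC(C)(C)C)=C1OC(C)(C)C | intermediate
6 | 1-bromoicosane | CCCCCCCCCCCCCCCCCCCCBr | starting material
7 | 1-iodoicosane | CCCCCCCCCCCCCCCCCCCCI | intermediate
8 | icosyllithium | [Li]CCCCCCCCCCCCCCCCCCCC | intermediate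
9 | lithium 2,3-di-tert-butoxy-4-[(tert-butyldimethylsilyl)oxy]-1-icosyl-4-(1-methoxyethenyl)cyclobut-2-en-1-olate (diastereomer mixture, racemic) | CCCCCCCCCCCCCCCCCCCCC1(O[Li])C(OC(C)(C)C)=C(OC(C)(C)C)C1(O[Si](C)(C)C(C)(C)C)C(=C)OC | intermediate
10 | 2,3-di-tert-butoxy-4-[(tert-butyldimethylsilyl)oxy]-1-icosyl-4-(1-methoxyethenyl)cyclobut-2-en-1-yl trifluoroacetate (diastereomer mixture, racemic) | CCCCCCCCCCCCCCCCCCCCC1(OC(=O)C(F)(F)F)C(OC(C)(C)C)=C(OC(C)(C)C)C1(O[Si](C)(C)C(C)(C)C)C(=C)OC | intermediate
11 | 2-tert-butoxy-4-[(tert-butyldimethylsilyl)oxy]-3-icosyl-4-(1-methoxyethenyl)cyclobut-2-en-1-one (racemic) | CCCCCCCCCCCCCCCCCCCCC1=C(OC(C)(C)C)C(=O)C1(O[Si](C)(C)C(C)(C)C)C(=C)OC | intermediate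
12 | 2-tert-butoxy-4-[(tert-butyldimethylsilyl)oxy]-3-icosyl-5-methoxyhexa-1,3,5-trien-1-one (ketenyl and methoxyvinyl groups cis on the central double bond) | CCCCCCCCCCCCCCCCCCCC/C(C(OC(C)(C)C)=C=O)=C(\O[Si](C)(C)C(C)(C)C)C(=C)OC | intermediate
13 | 2-tert-butoxy-4-[(tert-butyldimethylsilyl)oxy]-3-icosyl-5-methoxycyclohexa-2,4-dien-1-one | CCCCCCCCCCCCCCCCCCCCC1=C(OC(C)(C)C)C(=O)CC(OC)=C1O[Si](C)(C)C(C)(C)C | intermediate
14 | 2-tert-butoxy-4-[(tert-butyldimethylsilyl)oxy]-3-icosyl-5-methoxyphenol | CCCCCCCCCCCCCCCCCCCCc1c(OC(C)(C)C)c(O)cc(OC)c1O[Si](C)(C)C(C)(C)C | intermediate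
15 | 2-tert-butoxy-3-icosyl-5-methoxybenzene-1,4-diol | CCCCCCCCCCCCCCCCCCCCc1c(OC(C)(C)C)c(O)cc(OC)c1O | intermediate
16 | 2-tert-butoxy-3-icosyl-5-methoxy-1,4-benzoquinone | CCCCCCCCCCCCCCCCCCCCC1=C(OC(C)(C)C)C(=O)C=C(OC)C1=O | intermediate
17 | Irisoquin-D (2-hydroxy-3-icosyl-5-methoxy-1,4-benzoquinone) | CCCCCCCCCCCCCCCCCCCCC1=C(O)C(=O)C=C(OC)C1=O | target

**Step count and risks**

Total steps: 6. Longest linear sequence: 5 steps (steps 1, 3, 4, 5, 6; the branch through step 2 is equally long).

Steps most likely to fail:

1. Step 3. What may go wrong: incomplete iodine–lithium exchange because the long-chain iodide is poorly soluble at −78 °C; migration of the silyl group between the two vicinal oxygens at the alkoxide stage, which would send the ionization to the wrong carbon; or protonolysis of the 1-methoxyvinyl group if acid builds up during the anhydride-induced ionization. Fallback, setting out from 5 and 6 and coming back at 11: the chain is delivered as icosylmagnesium bromide F1, made from 6 and Mg turnings in THF and added to 5 at −78 °C. A buffered quench (aq. NH4Cl/NH3) should give the tertiary carbinol 2,3-di-tert-butoxy-4-[(tert-butyldimethylsilyl)oxy]-1-icosyl-4-(1-methoxyethenyl)cyclobut-2-en-1-ol F2. The transposition is then run as a separate, amine-buffered dehydration: MsCl and excess Et3N in CH2Cl2 at −40 °C convert F2 into the tertiary methanesulfonate 2,3-di-tert-butoxy-4-[(tert-butyldimethylsilyl)oxy]-1-icosyl-4-(1-methoxyethenyl)cyclobut-2-en-1-yl methanesulfonate F3, which should ionize and lose 2-methylpropene to give 11. This avoids iodide 7, the organolithium and any free acid.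

2. Step 4. What may go wrong: thermal loss of 2-methylpropene from the tert-butyl enol ether, or capture of the ketene before it cyclizes, if opening of the silyl ether needs prolonged heating. Fallback, setting out from 11 and coming back at 15: the silyl group is removed first (TBAF, AcOH, THF, 0 °C) to give 2-tert-butoxy-4-hydroxy-3-icosyl-4-(1-methoxyethenyl)cyclobut-2-en-1-one F4, the unprotected carbinol being the most thoroughly documented substrate class for this cascade. Heating F4 in degassed benzene at 80 °C should lead through 2-tert-butoxy-4-hydroxy-3-icosyl-5-methoxyhexa-1,3,5-trien-1-one F5 and 2-tert-butoxy-4-hydroxy-3-icosyl-5-methoxycyclohexa-2,4-dien-1-one F6 directly to hydroquinone 15, which is oxidized with Ag2O as in the second half of step 5.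

3. Step 5. What may go wrong: slow fluoride attack at a silyl ether flanked by two ortho substituents, or base-induced decomposition of the electron-rich hydroquinone before it is oxidized. Fallback, setting out from 14 and coming back at 16: the intact silyloxyphenol is oxidized directly with PhI(OAc)2 in MeCN/H2O at 0 °C. Trivalent iodine should convert the phenol into a phenoxonium ion, water adds at the para carbon and the hemiketal expels the silanol to give quinone 16 (oxidative desilylation of a para-oxygenated phenol). Should the tert-butyl ether be lost as well at this stage, the product would be 17 itself. This fallback makes no compound outside the compound list (F0).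

**Further compounds**

F1 | step 3 | icosylmagnesium bromide | CCCCCCCCCCCCCCCCCCCC[Mg]Br
F2 | step 3 | 2,3-di-tert-butoxy-4-[(tert-butyldimethylsilyl)oxy]-1-icosyl-4-(1-methoxyethenyl)cyclobut-2-en-1-ol (diastereomer mixture, racemic) | CCCCCCCCCCCCCCCCCCCCC1(O)C(OC(C)(C)C)=C(OC(C)(C)C)C1(O[Si](C)(C)C(C)(C)C)C(=C)OC
F3 | step 3 | 2,3-di-tert-butoxy-4-[(tert-butyldimethylsilyl)oxy]-1-icosyl-4-(1-methoxyethenyl)cyclobut-2-en-1-yl methanesulfonate (diastereomer mixture, racemic) | CCCCCCCCCCCCCCCCCCCCC1(OS(C)(=O)=O)C(OC(C)(C)C)=C(OC(C)(C)C)C1(O[Si](C)(C)C(C)(C)C)C(=C)OC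
F4 | step 4 | 2-tert-butoxy-4-hydroxy-3-icosyl-4-(1-methoxyethenyl)cyclobut-2-en-1-one (racemic) | CCCCCCCCCCCCCCCCCCCCC1=C(OC(C)(C)C)C(=O)C1(O)C(=C)OC
F5 | step 4 | 2-tert-butoxy-4-hydroxy-3-icosyl-5-methoxyhexa-1,3,5-trien-1-one (ketenyl and methoxyvinyl groups cis on the central double bond) | CCCCCCCCCCCCCCCCCCCC/C(C(OC(C)(C)C)=C=O)=C(\O)C(=C)OC
F6 | step 4 | 2-tert-butoxy-4-hydroxy-3-icosyl-5-methoxycyclohexa-2,4-dien-1-one | CCCCCCCCCCCCCCCCCCCCC1=C(OC(C)(C)C)C(=O)CC(OC)=C1O
F0 | step 5 | none | none
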